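The target's oxolan-2-one ring holds its carbonyl carbon C2 next to a fully substituted C3 that carries a hydroxyl and an arylmethyl group; this C2/C3 pair is treated as an isomerised 1,2-diketone. The route therefore rests on disconnecting the C3–CH2Ar bond and the O1–C2 bond back to an open-chain arylmethyl diketone. In one operation the key step closes the five-membered ring as a lactol, shifts the arylmethyl group to the neighbouring ketone carbon, sets the C3 stereocentre and leaves the lactone. Its precursor is a syn-aldol-derived hydroxymethyl diketone with the carbinol and both phenols silylated, unveiled last from a dithiane.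

Key step: step 14

Remark on the chemistry: Ar stands for 3-methoxy-4-(triisopropylsilyloxy)phenyl. The phenols and the carbinol are carried as TIPS ethers and only the primary hydroxyl as a TBS ether, so that mild acid frees the primary hydroxyl alone. Hydroxy diketone 22 is assumed to rest mainly as its ring tautomer 23; the two are numbered separately.

Step 1
Reactants: 1 vanillin (4-hydroxy-3-methoxybenzaldehyde)
Product: 2 3-methoxy-4-(triisopropylsilyloxy)benzaldehyde
Conditions: TIPSCl, imidazole, DMF, rt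
Reagents that add atoms: triisopropylsilyl chloride, CC(C)[Si](Cl)(C(C)C)C(C)C
Why: Imidazole-promoted O-silylation of the phenol gives a bulky aryl silyl ether that should outlast the organolithium, Lewis-acid and mild Brønsted-acid steps until the final fluoride treatment.

Step 2
Reactants: 2 3-methoxy-4-(triisopropylsilyloxy)benzaldehyde
Product: 3 [3-methoxy-4-(triisopropylsilyloxy)phenyl]methanol
Conditions: NaBH4, MeOH–THF, 0 °C
Reagents that add atoms: none
Why: Borohydride reduction of an aromatic aldehyde, to which the aryl TIPS ether is inert at 0 °C.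

Step 3
Reactants: 3 [3-methoxy-4-(triisopropylsilyloxy)phenyl]methanol
Product: 4 4-(bromomethyl)-2-methoxy-1-(triisopropylsilyloxy)benzene
Conditions: PBr3, Et2O, 0 °C; used crude
Reagents that add atoms: phosphorus tribromide, BrP(Br)Br
Why: Conversion of a benzylic alcohol into the bromide through its phosphite ester (SN2 by bromide), a standard preparation of electron-rich benzyl bromides that are used without storage.

Step 4
Reactants: 4 4-(bromomethyl)-2-methoxy-1-(triisopropylsilyloxy)benzene; 5 1,3-dithiane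
Product: 7 2-[3-methoxy-4-(triisopropylsilyloxy)benzyl]-1,3-dithiane, via 2-lithio-1,3-dithiane 6 (not isolated)
Conditions: 5, n-BuLi, THF, −30 °C; then 4, −78 → −20 °C
Reagents that add atoms: none
Why: Corey–Seebach alkylation of the soft dithianyl anion by a reactive benzylic bromide.

Step 5
Reactants: 8 methyl 3-hydroxypropanoate
Product: 9 methyl 3-(tert-butyldimethylsilyloxy)propanoate
Conditions: TBSCl, imidazole, CH2Cl2, 0 °C → rt
Reagents that add atoms: tert-butyldimethylsilyl chloride, CC(C)(C)[Si](C)(C)Cl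
Why: Routine silylation of a primary alcohol; TBS is chosen because it is the only silyl group in the later intermediates that mild acid removes.

Step 6
Reactants: 9 methyl 3-(tert-butyldimethylsilyloxy)propanoate
Product: 10 3-(tert-butyldimethylsilyloxy)propanoic acid
Conditions: LiOH·H2O, THF–H2O, 0 °C; then cold 1 M HCl to pH 4
Reagents that add atoms: lithium hydroxide, [Li+].[OH-]
Why: Saponification of a methyl ester at 0 °C, under which a primary TBS ether persists and β-elimination of the silyloxy group is slow.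

Step 7
Reactants: 10 3-(tert-butyldimethylsilyloxy)propanoic acid; 11 (R)-4-benzyl-1,3-oxazolidin-2-one
Product: 13 (R)-4-benzyl-3-[3-(tert-butyldimethylsilyloxy)propanoyl]-1,3-oxazolidin-2-one, via pivalic mixed anhydride 12 (not isolated)
Conditions: PivCl, Et3N, THF, −20 °C; then 11, LiCl, −20 °C → rt
Reagents that add atoms: none
Why: One-pot N-acylation of the oxazolidinone through the pivaloyl mixed anhydride with LiCl/Et3N activation, which attacks the less hindered carbonyl and needs no strong base.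

Step 8
Reactants: 13 (R)-4-benzyl-3-[3-(tert-butyldimethylsilyloxy)propanoyl]-1,3-oxazolidin-2-one; 2 3-methoxy-4-(triisopropylsilyloxy)benzaldehyde
Product: 16 (R)-4-benzyl-3-[(2R,3R)-2-[(tert-butyldimethylsilyloxy)methyl]-3-hydroxy-3-Ar-propanoyl]-1,3-oxazolidin-2-one, via Z-boron enolate 14 (not isolated), via boron aldolate 15 (not isolated)
Conditions: Bu2BOTf, i-Pr2NEt, CH2Cl2, −78 → 0 °C; then 2, −78 → 0 °C; pH 7 buffer, MeOH, H2O2, 0 °C
Reagents that add atoms: none
Why: Evans syn-aldol: the Z-dibutylboron enolate reacts through a closed Zimmerman–Traxler chair on the face away from the auxiliary benzyl group, so the (R)-auxiliary sets both the future Cβ centre and the carbinol centre as the (2R,3R) syn pair.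

Step 9
Reactants: 16 (R)-4-benzyl-3-[(2R,3R)-2-[(tert-butyldimethylsilyloxy)methyl]-3-hydroxy-3-Ar-propanoyl]-1,3-oxazolidin-2-one
Product: 17 (2R,3R)-2-[(tert-butyldimethylsilyloxy)methyl]-3-hydroxy-N-methoxy-N-methyl-3-Ar-propanamide
Conditions: MeONHMe·HCl, AlMe3, CH2Cl2, −20 → 0 °C; aqueous work-up
Reagents that add atoms: N,O-dimethylhydroxylamine hydrochloride, CNOC.Cl
Why: Aluminium-amide transamination of an aldol imide to the Weinreb amide, run on the free β-hydroxy compound because the aluminium alkoxide directs attack to the exocyclic carbonyl; the auxiliary is recovered.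

Step 10
Reactants: 17 (2R,3R)-2-[(tert-butyldimethylsilyloxy)methyl]-3-hydroxy-N-methoxy-N-methyl-3-Ar-propanamide
Product: 18 (2R,3R)-2-[(tert-butyldimethylsilyloxy)methyl]-N-methoxy-N-methyl-3-Ar-3-(triisopropylsilyloxy)propanamide
Conditions: TIPSOTf, 2,6-lutidine, CH2Cl2, 0 °C → rt
Reagents that add atoms: triisopropylsilyl triflate, CC(C)[Si](C(C)C)(C(C)C)OS(=O)(=O)C(F)(F)F
Why: Silyl triflate/lutidine silylation of a hindered secondary benzylic alcohol; the TIPS ether later keeps this oxygen from forming a competing lactol and from ionising.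

Step 11
Reactants: 7 2-[3-methoxy-4-(triisopropylsilyloxy)benzyl]-1,3-dithiane; 18 (2R,3R)-2-[(tert-butyldimethylsilyloxy)methyl]-N-methoxy-N-methyl-3-Ar-3-(triisopropylsilyloxy)propanamide
Product: 20 (2R,3R)-2-[(tert-butyldimethylsilyloxy)methyl]-1-{2-[3-methoxy-4-(triisopropylsilyloxy)benzyl]-1,3-dithian-2-yl}-3-Ar-3-(triisopropylsilyloxy)propan-1-one, via lithiated benzyl dithiane 19 (not isolated)
Conditions: 7, n-BuLi, THF, −25 °C; then 18, −78 → −30 °C; AcOH quench at −78 °C
Reagents that add atoms: none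
Why: Acylation of a Corey–Seebach anion by a Weinreb amide, whose chelated tetrahedral adduct survives until the cold acidic quench, so that no over-addition occurs and the α-centre is not exposed to base as a ketone.

Step 12
Reactants: 20 (2R,3R)-2-[(tert-butyldimethylsilyloxy)methyl]-1-{2-[3-methoxy-4-(triisopropylsilyloxy)benzyl]-1,3-dithian-2-yl}-3-Ar-3-(triisopropylsilyloxy)propan-1-one
Product: 21 (2R,3R)-2-(hydroxymethyl)-1-{2-[3-methoxy-4-(triisopropylsilyloxy)benzyl]-1,3-dithian-2-yl}-3-Ar-3-(triisopropylsilyloxy)propan-1-one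
Conditions: CSA (0.2 equiv), MeOH–CH2Cl2 (1:1), 0 °C
Reagents that add atoms: none
Why: Acid-catalysed methanolysis cleaves the unhindered primary alkyl TBS ether far faster than aryl or secondary TIPS ethers, and it is done while the second carbonyl is still masked so that no diketone has to pass through a deprotection.

Step 13
Reactants: 21 (2R,3R)-2-(hydroxymethyl)-1-{2-[3-methoxy-4-(triisopropylsilyloxy)benzyl]-1,3-dithian-2-yl}-3-Ar-3-(triisopropylsilyloxy)propan-1-one
Product: 22 (4R,5R)-4-(hydroxymethyl)-1,5-bis[3-methoxy-4-(triisopropylsilyloxy)phenyl]-5-(triisopropylsilyloxy)pentane-2,3-dione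
Conditions: PhI(OCOCF3)2, NaHCO3, MeCN–H2O (9:1), 0 °C; brief silica filtration, used at once
Reagents that add atoms: water, O
Why: Oxidative dethioacetalisation with a hypervalent iodine reagent (S-activation, C–S cleavage assisted by the neighbouring hydroxyl, hydrolysis) should release the second carbonyl directly as the lactol tautomer under bicarbonate buffering, so the enolisable open-chain benzyl diketone does not accumulate.

Step 14
Reactants: 22 (4R,5R)-4-(hydroxymethyl)-1,5-bis[3-methoxy-4-(triisopropylsilyloxy)phenyl]-5-(triisopropylsilyloxy)pentane-2,3-dione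
Product: 24 (3S,4R)-3-hydroxy-3-[3-methoxy-4-(triisopropylsilyloxy)benzyl]-4-[(R)-Ar(triisopropylsilyloxy)methyl]oxolan-2-one, via lactol 23 (not isolated)
Conditions: Yb(OTf)3 (20 mol %), CH2Cl2, 0 °C → rt, argon, no base or drying agent
Reagents that add atoms: none
Why: Proposed new method: the hydroxymethyl oxygen of 22 adds reversibly to the arylmethyl-bearing carbonyl (5-exo-trig hemiketalisation) to give lactol 23, in which Yb(III) held between the lactol hydroxyl and the ring ketone lets the arylmethyl group slide suprafacially from C2 to the ketone carbon C3 while the hemiketal collapses to the lactone carbonyl, a shift driven by exchanging a ketone and a hemiketal for an ester and a tertiary alcohol. The closest known reaction types are the α-ketol (acyloin) rearrangement and the intramolecular benzilic ester rearrangement, neither of which has been shown with an arylmethyl group leaving a lactol carbon. The new C3 stereocentre is controlled by the adjacent C4 centre: the lactol epimers interconvert through the open form, and the shift should run through the epimer whose arylmethyl group travels on the ring face opposite the bulky CH(OTIPS)Ar substituent, which leaves the hydroxyl cis to that substituent (3S). The step needs migration to win over enolisation or dehydration toward the benzylic CH2 and over epimerisation at C4; the base-free, weakly Lewis-acidic medium, the lactol resting state (which has no enolisable benzyl ketone) and the TIPS ether that keeps the carbinol oxygen from closing a rival lactol are there to secure this.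

Step 15
Reactants: 24 (3S,4R)-3-hydroxy-3-[3-methoxy-4-(triisopropylsilyloxy)benzyl]-4-[(R)-Ar(triisopropylsilyloxy)methyl]oxolan-2-one
Product: 25 (3S,4R)-3-hydroxy-3-(4-hydroxy-3-methoxybenzyl)-4-[(R)-hydroxy(4-hydroxy-3-methoxyphenyl)methyl]oxolan-2-one (CNP0352022.1)
Conditions: TBAF/AcOH (1:1, 6 equiv), THF, 0 °C → rt
Reagents that add atoms: none
Why: Fluoride cleaves the two aryl and the benzylic Si–O bonds, and the acetic acid buffer keeps phenoxide and alkoxide from building up, so that translactonisation onto the benzylic oxygen and quinone-methide chemistry should not start.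

Compound list
1 | vanillin (4-hydroxy-3-methoxybenzaldehyde) | COc1cc(C=O)ccc1O | starting material
2 | 3-methoxy-4-(triisopropylsilyloxy)benzaldehyde | COc1cc(C=O)ccc1O[Si](C(C)C)(C(C)C)C(C)C | intermediate
3 | [3-methoxy-4-(triisopropylsilyloxy)phenyl]methanol | COc1cc(CO)ccc1O[Si](C(C)C)(C(C)C)C(C)C | intermediate
4 | 4-(bromomethyl)-2-methoxy-1-(triisopropylsilyloxy)benzene | COc1cc(CBr)ccc1O[Si](C(C)C)(C(C)C)C(C)C | intermediate
5 | 1,3-dithiane | C1CSCSC1 | starting material
6 | 2-lithio-1,3-dithiane (not isolated) | [Li]C1SCCCS1 | intermediate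
7 | 2-[3-methoxy-4-(triisopropylsilyloxy)benzyl]-1,3-dithiane | COc1cc(CC2SCCCS2)ccc1O[Si](C(C)C)(C(C)C)C(C)C | intermediate
8 | methyl 3-hydroxypropanoate | COC(=O)CCO | starting material
9 | methyl 3-(tert-butyldimethylsilyloxy)propanoate | COC(=O)CCO[Si](C)(C)C(C)(C)C | intermediate
10 | 3-(tert-butyldimethylsilyloxy)propanoic acid | OC(=O)CCO[Si](C)(C)C(C)(C)C | intermediate
11 | (R)-4-benzyl-1,3-oxazolidin-2-one | O=C1N[C@H](Cc2ccccc2)CO1 | starting material
12 | 3-(tert-butyldimethylsilyloxy)propanoic pivalic anhydride (not isolated) | CC(C)(C)C(=O)OC(=O)CCO[Si](C)(C)C(C)(C)C | intermediate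
13 | (R)-4-benzyl-3-[3-(tert-butyldimethylsilyloxy)propanoyl]-1,3-oxazolidin-2-one | CC(C)(C)[Si](C)(C)OCCC(=O)N1[C@H](Cc2ccccc2)COC1=O | intermediate
14 | Z-dibutylboron enolate of 13 (not isolated) | CCCCB(CCCC)O/C(=C\CO[Si](C)(C)C(C)(C)C)N1[C@H](Cc2ccccc2)COC1=O | intermediate
15 | dibutylboron aldolate of 16 (not isolated) | O=C1OC[C@@H](Cc2ccccc2)N1C(=O)[C@H](CO[Si](C)(C)C(C)(C)C)[C@@H](OB(CCCC)CCCC)c3ccc(O[Si](C(C)C)(C(C)C)C(C)C)c(OC)c3 | intermediate
16 | (R)-4-benzyl-3-[(2R,3R)-2-[(tert-butyldimethylsilyloxy)methyl]-3-hydroxy-3-[3-methoxy-4-(triisopropylsilyloxy)phenyl]propanoyl]-1,3-oxazolidin-2-one | O=C1OC[C@@H](Cc2ccccc2)N1C(=O)[C@H](CO[Si](C)(C)C(C)(C)C)[C@@H](O)c3ccc(O[Si](C(C)C)(C(C)C)C(C)C)c(OC)c3 | intermediate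
17 | (2R,3R)-2-[(tert-butyldimethylsilyloxy)methyl]-3-hydroxy-N-methoxy-N-methyl-3-[3-methoxy-4-(triisopropylsilyloxy)phenyl]propanamide | CON(C)C(=O)[C@H](CO[Si](C)(C)C(C)(C)C)[C@@H](O)c1ccc(O[Si](C(C)C)(C(C)C)C(C)C)c(OC)c1 | intermediate
18 | (2R,3R)-2-[(tert-butyldimethylsilyloxy)methyl]-N-methoxy-N-methyl-3-[3-methoxy-4-(triisopropylsilyloxy)phenyl]-3-(triisopropylsilyloxy)propanamide | CON(C)C(=O)[C@H](CO[Si](C)(C)C(C)(C)C)[C@@H](O[Si](C(C)C)(C(C)C)C(C)C)c1ccc(O[Si](C(C)C)(C(C)C)C(C)C)c(OC)c1 | intermediate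
19 | 2-lithio-2-[3-methoxy-4-(triisopropylsilyloxy)benzyl]-1,3-dithiane (not isolated) | COc1cc(CC2([Li])SCCCS2)ccc1O[Si](C(C)C)(C(C)C)C(C)C | intermediate
20 | (2R,3R)-2-[(tert-butyldimethylsilyloxy)methyl]-1-{2-[3-methoxy-4-(triisopropylsilyloxy)benzyl]-1,3-dithian-2-yl}-3-[3-methoxy-4-(triisopropylsilyloxy)phenyl]-3-(triisopropylsilyloxy)propan-1-one | COc1cc(CC2(SCCCS2)C(=O)[C@H](CO[Si](C)(C)C(C)(C)C)[C@@H](O[Si](C(C)C)(C(C)C)C(C)C)c3ccc(O[Si](C(C)C)(C(C)C)C(C)C)c(OC)c3)ccc1O[Si](C(C)C)(C(C)C)C(C)C | intermediate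
21 | (2R,3R)-2-(hydroxymethyl)-1-{2-[3-methoxy-4-(triisopropylsilyloxy)benzyl]-1,3-dithian-2-yl}-3-[3-methoxy-4-(triisopropylsilyloxy)phenyl]-3-(triisopropylsilyloxy)propan-1-one | COc1cc(CC2(SCCCS2)C(=O)[C@H](CO)[C@@H](O[Si](C(C)C)(C(C)C)C(C)C)c3ccc(O[Si](C(C)C)(C(C)C)C(C)C)c(OC)c3)ccc1O[Si](C(C)C)(C(C)C)C(C)C | intermediate
22 | (4R,5R)-4-(hydroxymethyl)-1,5-bis[3-methoxy-4-(triisopropylsilyloxy)phenyl]-5-(triisopropylsilyloxy)pentane-2,3-dione (key-step precursor) | COc1cc(CC(=O)C(=O)[C@H](CO)[C@@H](O[Si](C(C)C)(C(C)C)C(C)C)c2ccc(O[Si](C(C)C)(C(C)C)C(C)C)c(OC)c2)ccc1O[Si](C(C)C)(C(C)C)C(C)C | intermediate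
23 | (4R)-2-hydroxy-2-[3-methoxy-4-(triisopropylsilyloxy)benzyl]-4-{(R)-[3-methoxy-4-(triisopropylsilyloxy)phenyl](triisopropylsilyloxy)methyl}oxolan-3-one, both C2 epimers (lactol, not isolated) | COc1cc(CC2(O)OC[C@H]([C@@H](O[Si](C(C)C)(C(C)C)C(C)C)c3ccc(O[Si](C(C)C)(C(C)C)C(C)C)c(OC)c3)C2=O)ccc1O[Si](C(C)C)(C(C)C)C(C)C | intermediate
24 | (3S,4R)-3-hydroxy-3-[3-methoxy-4-(triisopropylsilyloxy)benzyl]-4-{(R)-[3-methoxy-4-(triisopropylsilyloxy)phenyl](triisopropylsilyloxy)methyl}oxolan-2-one (key-step product) | COc1cc(C[C@@]2(O)C(=O)OC[C@@H]2[C@@H](O[Si](C(C)C)(C(C)C)C(C)C)c3ccc(O[Si](C(C)C)(C(C)C)C(C)C)c(OC)c3)ccc1O[Si](C(C)C)(C(C)C)C(C)C | intermediate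
25 | (3S,4R)-3-hydroxy-3-(4-hydroxy-3-methoxybenzyl)-4-[(R)-hydroxy(4-hydroxy-3-methoxyphenyl)methyl]oxolan-2-one | COc1cc(C[C@@]2(O)C(=O)OC[C@@H]2[C@@H](O)c2ccc(O)c(OC)c2)ccc1O | target

Total step count: 15.
Longest linear sequence: 11 steps (steps 5–15, from methyl 3-hydroxypropanoate 8 to 25).

Steps most likely to fail

1. Step 14. The arylmethyl shift may be slower than loss of water from the lactol toward the benzylic CH2 or than enolisation at C4, and the face selectivity of the migration may be poor. The fallback uses known chemistry only; it sets out from 18 and comes back at 24. DIBAL-H (THF, −78 °C) should reduce 18 to the (2R,3R)-aldehyde F1. Addition of tris(methylthio)methyllithium (HC(SMe)3, n-BuLi, THF, −78 °C) gives the tris(methylthio)methyl carbinol F2 as carbinol epimers, both usable. Mercury(II)-assisted methanolysis (HgCl2, HgO, MeOH–H2O) gives the α-hydroxy methyl ester F3. CSA in MeOH then removes the primary TBS group and the freed hydroxyl closes to the α-hydroxy lactone F4. The dianion of F4 (LDA, 2.2 equiv, THF–DMPU, −78 °C) is C-alkylated with bromide 4 on the face anti to the C4 substituent, the established entry to trans 3-benzyl-3-hydroxy butyrolactone lignans, to reach 24.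

2. Step 13. C–S cleavage of an acyl dithiane is slow because the carbonyl disfavours ionisation, which leaves time for oxidation of the electron-rich rings or for acid-induced dehydration of the lactol. The fallback sets out from 20 and comes back at 22. Hydride reduction of the ketone (DIBAL-H, −78 °C) gives the dithianyl carbinol F5. This ordinary dithiane is then hydrolysed alkylatively (MeI, CaCO3, aqueous MeCN) to the acyloin F6. Bicarbonate-buffered Dess–Martin oxidation gives the silyloxy diketone F7, and HF·pyridine/pyridine in THF removes the primary TBS group to give 22.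

3. Step 11. The hindered tertiary dithianyl anion may act as a base toward the α-branched Weinreb amide (enolisation, then loss of silanolate) or may fail to add. The fallback sets out from 18 and comes back at 20. The unhindered 2-lithio-1,3-dithiane 6 (from 5) is acylated by 18 to give the 2-acyl-1,3-dithiane F8. Its acidic C2–H is removed (NaH, THF–DMF, 0 °C) and the soft carbanion is C-benzylated with bromide 4 to give 20.

Further compounds
F1 | step 14 | (2R,3R)-2-[(tert-butyldimethylsilyloxy)methyl]-3-[3-methoxy-4-(triisopropylsilyloxy)phenyl]-3-(triisopropylsilyloxy)propanal | O=C[C@H](CO[Si](C)(C)C(C)(C)C)[C@@H](O[Si](C(C)C)(C(C)C)C(C)C)c1ccc(O[Si](C(C)C)(C(C)C)C(C)C)c(OC)c1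
F2 | step 14 | tris(methylthio)methyl carbinol from F1 (carbinol epimers; other centres as in 18) | CSC(SC)(SC)C(O)[C@H](CO[Si](C)(C)C(C)(C)C)[C@@H](O[Si](C(C)C)(C(C)C)C(C)C)c1ccc(O[Si](C(C)C)(C(C)C)C(C)C)c(OC)c1
F3 | step 14 | methyl 2-hydroxy-3-[(tert-butyldimethylsilyloxy)methyl]-4-[3-methoxy-4-(triisopropylsilyloxy)phenyl]-4-(triisopropylsilyloxy)butanoate (C2 epimers) | COC(=O)C(O)[C@H](CO[Si](C)(C)C(C)(C)C)[C@@H](O[Si](C(C)C)(C(C)C)C(C)C)c1ccc(O[Si](C(C)C)(C(C)C)C(C)C)c(OC)c1
F4 | step 14 | 3-hydroxy-4-{(R)-[3-methoxy-4-(triisopropylsilyloxy)phenyl](triisopropylsilyloxy)methyl}oxolan-2-one (C3 epimers; C4 as in 24) | O=C1OC[C@H]([C@@H](O[Si](C(C)C)(C(C)C)C(C)C)c2ccc(O[Si](C(C)C)(C(C)C)C(C)C)c(OC)c2)C1O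
F5 | step 13 | dithianyl carbinol from reduction of 20 (carbinol epimers) | COc1cc(CC2(SCCCS2)C(O)[C@H](CO[Si](C)(C)C(C)(C)C)[C@@H](O[Si](C(C)C)(C(C)C)C(C)C)c3ccc(O[Si](C(C)C)(C(C)C)C(C)C)c(OC)c3)ccc1O[Si](C(C)C)(C(C)C)C(C)C
F6 | step 13 | acyloin: 4-[(tert-butyldimethylsilyloxy)methyl]-3-hydroxy-1,5-bis[3-methoxy-4-(triisopropylsilyloxy)phenyl]-5-(triisopropylsilyloxy)pentan-2-one (C3 epimers) | COc1cc(CC(=O)C(O)[C@H](CO[Si](C)(C)C(C)(C)C)[C@@H](O[Si](C(C)C)(C(C)C)C(C)C)c2ccc(O[Si](C(C)C)(C(C)C)C(C)C)c(OC)c2)ccc1O[Si](C(C)C)(C(C)C)C(C)C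
F7 | step 13 | (4R,5R)-4-[(tert-butyldimethylsilyloxy)methyl]-1,5-bis[3-methoxy-4-(triisopropylsilyloxy)phenyl]-5-(triisopropylsilyloxy)pentane-2,3-dione | COc1cc(CC(=O)C(=O)[C@H](CO[Si](C)(C)C(C)(C)C)[C@@H](O[Si](C(C)C)(C(C)C)C(C)C)c2ccc(O[Si](C(C)C)(C(C)C)C(C)C)c(OC)c2)ccc1O[Si](C(C)C)(C(C)C)C(C)C
F8 | step 11 | (2R,3R)-2-[(tert-butyldimethylsilyloxy)methyl]-1-(1,3-dithian-2-yl)-3-[3-methoxy-4-(triisopropylsilyloxy)phenyl]-3-(triisopropylsilyloxy)propan-1-one | O=C(C1SCCCS1)[C@H](CO[Si](C)(C)C(C)(C)C)[C@@H](O[Si](C(C)C)(C(C)C)C(C)C)c1ccc(O[Si](C(C)C)(C(C)C)C(C)C)c(OC)c1
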